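Target numbering: C1 quaternary carbinol, C2 ketone, C3 CH2, C4 CHOH, C5 CHOBz, C6 CHOH of the cyclohexanone ring; C7 exocyclic CH2. Everything rests on the C1–C7 disconnection. C1 lies α to the C2 carbonyl and shares a cis-diol with C6, so the ring is traced back to a C1=C6 enone: a Morita–Baylis–Hillman reaction with formaldehyde forges C1–C7 at the enone α-carbon in one operation, and dihydroxylation anti to the C5 benzoate later sets C1 and C6 together. The precursor, (4S,5R)-4-benzoyloxy-5-silyloxycyclohex-2-enone, comes from (−)-quinic acid, whose carboxyl-bearing carbon unexpectedly becomes C2 and whose cis-diol becomes C4/C5.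

Key step: step 6

Assumption: compounds 2–5 are described with quinic acid numbering (C1 carries the carboxyl carbon, C3/C4 are the cis-diol, C5 carries the lactonising hydroxyl); later compounds use cyclohexenone or target numbering.

Step 1
Reactants: 1 (−)-quinic acid
Product: 2 quinide (1,5-γ-lactone of quinic acid; 1,3,4-trihydroxy-6-oxabicyclo[3.2.1]octan-7-one)
Conditions: p-TsOH·H2O (cat.), DMF/toluene, reflux, Dean–Stark
Reagents that add atoms: none
Why: Acid-catalysed lactonisation of the C1 carboxyl onto the cis-disposed C5 hydroxyl closes the bicyclic γ-lactone with azeotropic removal of water, which locks the ring and differentiates the three secondary hydroxyls without touching a stereocentre.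

Step 2
Reactants: 2 quinide
Product: 3 3-O-(tert-butyldimethylsilyl)quinide
Conditions: TBSCl (1.1 equiv), imidazole, DMF, 0 °C → rt
Reagents that add atoms: tert-butyldimethylsilyl chloride, CC(C)(C)[Si](C)(C)Cl
Why: Regioselective silylation: in the rigid lactone the C3 hydroxyl is equatorial and most accessible, whereas C4–OH is axial and C1–OH tertiary, so one equivalent of silyl chloride should take O3 only (the later O4 of the target).

Step 3
Reactants: 3 3-O-(tert-butyldimethylsilyl)quinide
Product: 4 4-O-benzoyl-3-O-(tert-butyldimethylsilyl)quinide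
Conditions: BzCl (1.3 equiv), pyridine, DMAP (cat.), CH2Cl2, 0 °C → rt
Reagents that add atoms: benzoyl chloride, O=C(Cl)c1ccccc1
Why: Acylation of the only remaining secondary hydroxyl (C4) installs the future C5 benzoate, while the tertiary bridgehead C1–OH should stay free under these stoichiometric conditions.

Step 4
Reactants: 4 4-O-benzoyl-3-O-(tert-butyldimethylsilyl)quinide
Product: 6 (3R,4S,5R)-4-(benzoyloxy)-3-[(tert-butyldimethylsilyl)oxy]-5-hydroxycyclohexan-1-one, via triol 5 (not isolated)
Conditions: NaBH4, EtOH, 0 °C; 1 M HCl to pH 4; then NaIO4, H2O (pH 6), 0 °C → rt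
Reagents that add atoms: none
Why: Hydride reduction of the strained α-hydroxy lactone (far faster than attack on the benzoate) unmasks a tertiary/primary 1,2-diol, which periodate glycol cleavage (Malaprade reaction) excises as formaldehyde to leave the ketone, with C3, C4 and C5 untouched.

Step 5
Reactants: 6 (3R,4S,5R)-4-(benzoyloxy)-3-[(tert-butyldimethylsilyl)oxy]-5-hydroxycyclohexan-1-one
Product: 8 (4S,5R)-4-(benzoyloxy)-5-[(tert-butyldimethylsilyl)oxy]cyclohex-2-en-1-one, via mesylate 7 (not isolated)
Conditions: MsCl, Et3N, CH2Cl2, 0 °C → rt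
Reagents that add atoms: none
Why: Mesylation of the β-hydroxyl followed by E1cB elimination gives the conjugated enone, the β′-silyloxy group being a much poorer leaving group and therefore retained.

Step 6
Reactants: 8 (4S,5R)-4-(benzoyloxy)-5-[(tert-butyldimethylsilyl)oxy]cyclohex-2-en-1-one
Product: 9 (4S,5R)-4-(benzoyloxy)-5-[(tert-butyldimethylsilyl)oxy]-2-(hydroxymethyl)cyclohex-2-en-1-one
Conditions: 37% aq. HCHO (3 equiv), imidazole (1 equiv), THF/1 M aq. NaHCO3, rt
Reagents that add atoms: formaldehyde, C=O
Why: Morita–Baylis–Hillman reaction: imidazole adds reversibly to C6 of the enone (β-carbon, anti to the C5 benzoate), the C1 enolate so generated attacks formaldehyde to form the C1–C7 bond, and proton transfer with E1cB loss of imidazole restores the C1=C6 enone. The closest known reaction type is the amine-catalysed aqueous α-hydroxymethylation of cyclic enones with formalin, which is established for γ-oxygenated cyclohexenones and cyclopentenones. No ring is closed and no stereocentre is created (C1 stays sp2 and is set in step 8); C4 and C5 are not touched. The step needs site selectivity for C1 over C3 and must outrun base-induced enolisation toward C3 with loss of the C4 silyloxy group (aromatisation); the catalytic cycle creates enolate character only at C1, the medium is buffered near pH 8, and the silyloxy group is a poor leaving group.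

Step 7
Reactants: 9 (4S,5R)-4-(benzoyloxy)-5-[(tert-butyldimethylsilyl)oxy]-2-(hydroxymethyl)cyclohex-2-en-1-one
Product: 10 (4S,5R)-4-(benzoyloxy)-2-[(benzoyloxy)methyl]-5-[(tert-butyldimethylsilyl)oxy]cyclohex-2-en-1-one
Conditions: BzCl (1.2 equiv), pyridine, CH2Cl2, 0 °C
Reagents that add atoms: benzoyl chloride, O=C(Cl)c1ccccc1
Why: Acylation of the unhindered primary allylic alcohol with benzoyl chloride in pyridine (no nucleophilic catalyst, to avoid SN2′ chemistry of the allylic ester) completes the C7 benzoate.

Step 8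
Reactants: 10 (4S,5R)-4-(benzoyloxy)-2-[(benzoyloxy)methyl]-5-[(tert-butyldimethylsilyl)oxy]cyclohex-2-en-1-one
Product: 11 [(1S,4R,5S,6S)-5-(benzoyloxy)-4-[(tert-butyldimethylsilyl)oxy]-1,6-dihydroxy-2-oxocyclohexyl]methyl benzoate
Conditions: RuCl3·3H2O (5 mol %), NaIO4 (1.5 equiv), EtOAc/MeCN/H2O (3:3:1), 0 °C, 3–5 min; then aq. Na2S2O3
Reagents that add atoms: sodium periodate, [Na+].[O-]I(=O)(=O)=O; water, O
Why: Ruthenium tetroxide-catalysed syn-dihydroxylation ([3+2] addition, flash dihydroxylation of an electron-poor enone) should occur on the ring face opposite the allylic C5 benzoate and the C4 silyloxy group, so that substrate control sets C1 (tertiary OH cis to C6–OH, CH2OBz on the benzoate face) and C6 in one operation.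

Step 9
Reactants: 11 [(1S,4R,5S,6S)-5-(benzoyloxy)-4-[(tert-butyldimethylsilyl)oxy]-1,6-dihydroxy-2-oxocyclohexyl]methyl benzoate
Product: 12 [(1S,4R,5R,6S)-5-(benzoyloxy)-1,4,6-trihydroxy-2-oxocyclohexyl]methyl benzoate (CNP0127041.1)
Conditions: 48% aq. HF, MeCN, 0 °C → rt
Reagents that add atoms: none
Why: Fluoride-mediated desilylation under acidic, base-free conditions frees the C4 hydroxyl while avoiding the β-dehydration of the hydroxy ketone and the benzoyl migration that basic fluoride sources would invite; no stereocentre is affected.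

Compound list
1 | (−)-quinic acid, (1S,3R,4S,5R)-1,3,4,5-tetrahydroxycyclohexane-1-carboxylic acid | OC(=O)[C@]1(O)C[C@@H](O)[C@@H](O)[C@H](O)C1 | starting material
2 | quinide (1,5-γ-lactone of quinic acid) | O=C2[C@]1(O)C[C@@H](O)[C@@H](O)[C@H](O2)C1 | intermediate
3 | 3-O-(tert-butyldimethylsilyl)quinide | O=C2[C@]1(O)C[C@@H](O[Si](C)(C)C(C)(C)C)[C@@H](O)[C@H](O2)C1 | intermediate
4 | 4-O-benzoyl-3-O-(tert-butyldimethylsilyl)quinide | O=C2[C@]1(O)C[C@@H](O[Si](C)(C)C(C)(C)C)[C@@H](OC(=O)c3ccccc3)[C@H](O2)C1 | intermediate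
5 | triol: 1-(hydroxymethyl)cyclohexane-1,5-diol bearing 3-OTBS and 4-OBz (quinic numbering, configuration of 1 retained) | OC[C@]1(O)C[C@@H](O[Si](C)(C)C(C)(C)C)[C@@H](OC(=O)c2ccccc2)[C@H](O)C1 | intermediate
6 | (3R,4S,5R)-4-(benzoyloxy)-3-[(tert-butyldimethylsilyl)oxy]-5-hydroxycyclohexan-1-one | O=C1C[C@@H](O[Si](C)(C)C(C)(C)C)[C@@H](OC(=O)c2ccccc2)[C@H](O)C1 | intermediate
7 | mesylate: (3R,4R,5R)-4-(benzoyloxy)-3-[(tert-butyldimethylsilyl)oxy]-5-[(methylsulfonyl)oxy]cyclohexan-1-one | O=C1C[C@@H](O[Si](C)(C)C(C)(C)C)[C@@H](OC(=O)c2ccccc2)[C@H](OS(C)(=O)=O)C1 | intermediate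
8 | (4S,5R)-4-(benzoyloxy)-5-[(tert-butyldimethylsilyl)oxy]cyclohex-2-en-1-one | O=C1C[C@@H](O[Si](C)(C)C(C)(C)C)[C@@H](OC(=O)c2ccccc2)C=C1 | intermediate
9 | (4S,5R)-4-(benzoyloxy)-5-[(tert-butyldimethylsilyl)oxy]-2-(hydroxymethyl)cyclohex-2-en-1-one | O=C1C[C@@H](O[Si](C)(C)C(C)(C)C)[C@@H](OC(=O)c2ccccc2)C=C1CO | intermediate
10 | (4S,5R)-4-(benzoyloxy)-2-[(benzoyloxy)methyl]-5-[(tert-butyldimethylsilyl)oxy]cyclohex-2-en-1-one | O=C1C[C@@H](O[Si](C)(C)C(C)(C)C)[C@@H](OC(=O)c2ccccc2)C=C1COC(=O)c1ccccc1 | intermediate
11 | [(1S,4R,5S,6S)-5-(benzoyloxy)-4-[(tert-butyldimethylsilyl)oxy]-1,6-dihydroxy-2-oxocyclohexyl]methyl benzoate | O=C(OC[C@@]1(O)C(=O)C[C@@H](O[Si](C)(C)C(C)(C)C)[C@@H](OC(=O)c2ccccc2)[C@@H]1O)c1ccccc1 | intermediate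
12 | [(1S,4R,5R,6S)-5-(benzoyloxy)-1,4,6-trihydroxy-2-oxocyclohexyl]methyl benzoate | O=C(OC[C@@]1(O)C(=O)C[C@@H](O)[C@@H](OC(=O)c2ccccc2)[C@@H]1O)c1ccccc1 | target

Total step count: 9. Longest linear sequence: 9 steps (fully linear, 1 → 12).

Steps most likely to fail

Step 6 (key step). The mild base may enolise the enone toward C3, expel the C4 silyloxy group and aromatise the ring, or the hindered catalyst-bound enolate may capture formaldehyde too slowly. The fallback makes the same C1–C7 bond by cross-coupling instead of organocatalysis. It sets out from 8: α-iodination (I2, pyridine, CH2Cl2, 0 °C → rt) should give (4S,5R)-4-(benzoyloxy)-5-[(tert-butyldimethylsilyl)oxy]-2-iodocyclohex-2-en-1-one F1. A Stille coupling of this vinyl iodide with (tributylstannyl)methanol (Pd2(dba)3, AsPh3, CuI, NMP, 50 °C) transfers the hydroxymethyl group to C1 under non-basic conditions and comes back to the route at 9.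

Step 4. Once the C5 alkoxide is unmasked under the basic hydride conditions, the benzoyl group may migrate from O4 to O5 (or be partly lost), so that the later mesylation/elimination would act on the wrong oxygen. The fallback makes the position of the benzoate irrelevant. It sets out from crude 6 (benzoyl on either oxygen): BzCl, pyridine, DMAP, CH2Cl2 acylates whichever hydroxyl is free and converges on (3R,4S,5R)-4,5-bis(benzoyloxy)-3-[(tert-butyldimethylsilyl)oxy]cyclohexan-1-one F2. DBU (CH2Cl2, 0 °C) then removes the β-benzoyloxy group by E1cB elimination, the γ-benzoate staying, and the sequence comes back at 8.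

Step 9. Cleavage of the secondary silyl ether flanked by a cis-benzoate may be slow, and long acid exposure of the product could allow O5 → O4 benzoyl migration or dehydration of the β-hydroxy ketone. The fallback reverses the order of the last two operations. It sets out from 10: desilylation at the more robust enone stage (48% aq. HF, MeCN, 0 °C) should give (4S,5R)-4-(benzoyloxy)-2-[(benzoyloxy)methyl]-5-hydroxycyclohex-2-en-1-one F3. Osmium-catalysed dihydroxylation of this free alcohol (OsO4 cat., NMO, citric acid, t-BuOH/H2O, rt), again anti to the C5 benzoate, comes back to the route directly at 12, so that the sensitive product never sees a deprotection step.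

Further compounds
F1 | step 6 | (4S,5R)-4-(benzoyloxy)-5-[(tert-butyldimethylsilyl)oxy]-2-iodocyclohex-2-en-1-one | O=C1C[C@@H](O[Si](C)(C)C(C)(C)C)[C@@H](OC(=O)c2ccccc2)C=C1I
F2 | step 4 | (3R,4S,5R)-4,5-bis(benzoyloxy)-3-[(tert-butyldimethylsilyl)oxy]cyclohexan-1-one | O=C1C[C@@H](O[Si](C)(C)C(C)(C)C)[C@@H](OC(=O)c2ccccc2)[C@H](OC(=O)c2ccccc2)C1
F3 | step 9 | (4S,5R)-4-(benzoyloxy)-2-[(benzoyloxy)methyl]-5-hydroxycyclohex-2-en-1-one | O=C1C[C@@H](O)[C@@H](OC(=O)c2ccccc2)C=C1COC(=O)c1ccccc1
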